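**Retrosynthetic overview**
1. The target flavone comes from ynone 13 by acid removal of three MOM groups and 6-endo oxa-Michael closure; the pyranone ring C is the only ring formed, and it is formed last.
2. Key step: ynone 13 is assembled in one Pd-catalysed three-component carbonylative Sonogashira coupling of aryl iodide 4 (ring A), CO (becomes C4) and arylacetylene 12 (C2, C3 and ring B).
3. Iodide 4 comes from 5-methoxyresorcinol by bis-MOM protection and C2-selective directed ortho-metalation/iodination; its symmetry means either phenol gives the same 5-OH/7-OMe flavone.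
4. Alkyne 12 comes from 1-bromo-2,4,5-trimethoxybenzene by Sonogashira coupling, then directed ortho-metalation/borylation/oxidation to place the 3'-OH between two OMe groups, MOM protection and desilylation.
5. Rings A and B are bought intact; no acetophenone, chalcone or Baker–Venkataraman step is used.

Assumption: the target is achiral (planar flavone, no stereocentres), so "single enantiomer" needs no stereocontrol.

**Step 1**
Reactants: 1 5-methoxybenzene-1,3-diol (5-methoxyresorcinol)
Product: 2 1-methoxy-3,5-bis(methoxymethoxy)benzene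
Conditions: MOMCl (2.5 equiv), i-Pr2NEt (3 equiv), CH2Cl2, 0 °C → rt
Reagents that add atoms: chloromethyl methyl ether (MOMCl), COCCl
Why: Base-mediated O-alkylation of both phenols (MOM acetal protection) gives ethers that later direct the lithiation and fall off in the final acid step.

**Step 2**
Reactants: 2 1-methoxy-3,5-bis(methoxymethoxy)benzene
Product: 4 2-iodo-5-methoxy-1,3-bis(methoxymethoxy)benzene, via aryllithium 3 (not isolated)
Conditions: n-BuLi (1.1 equiv), THF, 0 °C, 1 h; then I2, THF, −78 °C → rt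
Reagents that add atoms: iodine, II
Why: Directed ortho-metalation takes the C–H flanked by two chelating OMOM groups (stronger directors than OMe), and the aryllithium is trapped by iodine.

**Step 3**
Reactants: 5 1-bromo-2,4,5-trimethoxybenzene; 6 ethynyltriisopropylsilane
Product: 7 triisopropyl[(2,4,5-trimethoxyphenyl)ethynyl]silane
Conditions: PdCl2(PhCN)2 (3 mol%), P(t-Bu)3·HBF4 (6 mol%), CuI (2 mol%), i-Pr2NH, dioxane, rt → 50 °C
Reagents that add atoms: none
Why: Sonogashira coupling, where the bulky electron-rich phosphine allows oxidative addition into the electron-rich aryl bromide and the TIPS group masks the alkyne C–H for the next step.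

**Step 4**
Reactants: 7 triisopropyl[(2,4,5-trimethoxyphenyl)ethynyl]silane
Product: 10 2,3,6-trimethoxy-5-[(triisopropylsilyl)ethynyl]phenol, via aryllithium 8 (not isolated), via dimethyl arylboronate 9 (not isolated)
Conditions: s-BuLi (1.2 equiv), TMEDA, THF, −78 → −40 °C; B(OMe)3, −78 °C → rt; then AcOH, 30% H2O2, 0 °C → rt
Reagents that add atoms: trimethyl borate, COB(OC)OC (atoms kept only in intermediate 9); hydrogen peroxide, OO
Why: Directed ortho-metalation occurs at the only C–H flanked by two OMe groups (the other ring C–H has one OMe neighbour and the hindered silyl alkyne is inert at low temperature), followed by borylation and boronate oxidation (1,2-aryl shift from B to O) to the phenol.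

**Step 5**
Reactants: 10 2,3,6-trimethoxy-5-[(triisopropylsilyl)ethynyl]phenol
Product: 11 triisopropyl{[2,4,5-trimethoxy-3-(methoxymethoxy)phenyl]ethynyl}silane
Conditions: MOMCl (2 equiv), i-Pr2NEt (3 equiv), CH2Cl2, 0 → 40 °C
Reagents that add atoms: chloromethyl methyl ether (MOMCl), COCCl
Why: MOM protection (O-alkylation) stops the phenol from trapping the aroyl-palladium intermediate of step 7 as an aryl ester.

**Step 6**
Reactants: 11 triisopropyl{[2,4,5-trimethoxy-3-(methoxymethoxy)phenyl]ethynyl}silane
Product: 12 1-ethynyl-2,4,5-trimethoxy-3-(methoxymethoxy)benzene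
Conditions: TBAF (1.1 equiv), THF, 0 °C → rt
Reagents that add atoms: none
Why: Fluoride-mediated protodesilylation of the alkynylsilane leaves the MOM and methyl ethers untouched.

**Step 7**
Reactants: 4 2-iodo-5-methoxy-1,3-bis(methoxymethoxy)benzene; 12 1-ethynyl-2,4,5-trimethoxy-3-(methoxymethoxy)benzene
Product: 13 1-[4-methoxy-2,6-bis(methoxymethoxy)phenyl]-3-[2,4,5-trimethoxy-3-(methoxymethoxy)phenyl]prop-2-yn-1-one
Conditions: PdCl2(PPh3)2 (5 mol%), Et3N (3 equiv), THF, CO (5 bar), 60 °C (copper-free)
Reagents that add atoms: carbon monoxide, [C-]#[O+]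
Why: Carbonylative Sonogashira coupling, in which oxidative addition into the C–I bond is followed by CO insertion (fast for an electron-rich, di-ortho-substituted aryl-Pd, which also slows direct alkynylation) and alkynyl transfer/reductive elimination to the ynone.

**Step 8**
Reactants: 13 1-[4-methoxy-2,6-bis(methoxymethoxy)phenyl]-3-[2,4,5-trimethoxy-3-(methoxymethoxy)phenyl]prop-2-yn-1-one
Product: 15 5-hydroxy-2-(3-hydroxy-2,4,5-trimethoxyphenyl)-7-methoxy-4H-chromen-4-one (5,3'-dihydroxy-7,2',4',5'-tetramethoxyflavone), via trihydroxy ynone 14 (not isolated)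
Conditions: 3 M HCl in MeOH, 50 °C
Reagents that add atoms: none
Why: Acid methanolysis of the three MOM acetals frees ynone 14, whose ortho phenol adds 6-endo-dig to the acid-activated ynone (intramolecular oxa-Michael cyclisation), and because the two ortho OH groups are equivalent only the 5-hydroxy-7-methoxy flavone can form.

**Compound list**
1 | 5-methoxybenzene-1,3-diol (5-methoxyresorcinol) | COc1cc(O)cc(O)c1 | starting material
2 | 1-methoxy-3,5-bis(methoxymethoxy)benzene | COCOc1cc(OC)cc(OCOC)c1 | intermediate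
3 | [4-methoxy-2,6-bis(methoxymethoxy)phenyl]lithium | [Li]c1c(OCOC)cc(OC)cc1OCOC | intermediate
4 | 2-iodo-5-methoxy-1,3-bis(methoxymethoxy)benzene | COCOc1cc(OC)cc(OCOC)c1I | intermediate
5 | 1-bromo-2,4,5-trimethoxybenzene | COc1cc(OC)c(Br)cc1OC | starting material
6 | ethynyltriisopropylsilane | C#C[Si](C(C)C)(C(C)C)C(C)C | starting material
7 | triisopropyl[(2,4,5-trimethoxyphenyl)ethynyl]silane | COc1cc(OC)c(C#C[Si](C(C)C)(C(C)C)C(C)C)cc1OC | intermediate
8 | {2,3,6-trimethoxy-5-[(triisopropylsilyl)ethynyl]phenyl}lithium | [Li]c1c(OC)c(OC)cc(C#C[Si](C(C)C)(C(C)C)C(C)C)c1OC | intermediate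
9 | dimethyl {2,3,6-trimethoxy-5-[(triisopropylsilyl)ethynyl]phenyl}boronate | COB(OC)c1c(OC)c(OC)cc(C#C[Si](C(C)C)(C(C)C)C(C)C)c1OC | intermediate
10 | 2,3,6-trimethoxy-5-[(triisopropylsilyl)ethynyl]phenol | COc1cc(C#C[Si](C(C)C)(C(C)C)C(C)C)c(OC)c(O)c1OC | intermediate
11 | triisopropyl{[2,4,5-trimethoxy-3-(methoxymethoxy)phenyl]ethynyl}silane | COCOc1c(OC)c(OC)cc(C#C[Si](C(C)C)(C(C)C)C(C)C)c1OC | intermediate
12 | 1-ethynyl-2,4,5-trimethoxy-3-(methoxymethoxy)benzene | C#Cc1cc(OC)c(OC)c(OCOC)c1OC | intermediate
13 | 1-[4-methoxy-2,6-bis(methoxymethoxy)phenyl]-3-[2,4,5-trimethoxy-3-(methoxymethoxy)phenyl]prop-2-yn-1-one | COCOc1cc(OC)cc(OCOC)c1C(=O)C#Cc1cc(OC)c(OC)c(OCOC)c1OC | intermediate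
14 | 1-(2,6-dihydroxy-4-methoxyphenyl)-3-(3-hydroxy-2,4,5-trimethoxyphenyl)prop-2-yn-1-one | COc1cc(O)c(C(=O)C#Cc2cc(OC)c(OC)c(O)c2OC)c(O)c1 | intermediate
15 | 5-hydroxy-2-(3-hydroxy-2,4,5-trimethoxyphenyl)-7-methoxy-4H-chromen-4-one (5,3'-dihydroxy-7,2',4',5'-tetramethoxyflavone) | COc1cc(O)c2c(=O)cc(-c3cc(OC)c(OC)c(O)c3OC)oc2c1 | target

**Totals**
Total step count: 8.
Longest linear sequence: 6 steps (5 → 7 → 10 → 11 → 12 → 13 → 15, steps 3 to 8).

**Three steps most likely to fail, with fallbacks**

Step 7 (carbonylative coupling of a di-ortho-alkoxy aryl iodide; possible direct Sonogashira product or slow turnover). The fallback sets out from 2 and 12, drops CO and palladium, and comes back at 13. Compound 2 is lithiated as in step 2 (aryllithium 3) but quenched with DMF to give 4-methoxy-2,6-bis(methoxymethoxy)benzaldehyde F1. Alkyne 12 is deprotonated with n-BuLi (THF, −78 °C) and added to F1 to give racemic 1-[4-methoxy-2,6-bis(methoxymethoxy)phenyl]-3-[2,4,5-trimethoxy-3-(methoxymethoxy)phenyl]prop-2-yn-1-ol F2. Oxidation of F2 with MnO2 (CH2Cl2, rt) gives ynone 13, and step 8 follows unchanged.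

Step 4 (site of lithiation and tolerance of the silyl alkyne toward s-BuLi). The fallback sets out from 5, installs the oxygen before the alkyne using silicon as an RLi-inert placeholder that also shields the neighbouring C–H, and comes back at 11. Bromine–lithium exchange on 5 (n-BuLi, THF, −78 °C) and trapping with Me3SiCl give trimethyl(2,4,5-trimethoxyphenyl)silane F3. Ortho-lithiation between the two OMe groups (n-BuLi, TMEDA, THF, 0 °C), B(OMe)3 and then H2O2 give 2,3,6-trimethoxy-5-(trimethylsilyl)phenol F4. MOMCl/i-Pr2NEt gives trimethyl[2,4,5-trimethoxy-3-(methoxymethoxy)phenyl]silane F5. Ipso-iododesilylation with ICl (CH2Cl2, −78 °C) gives 1-iodo-2,4,5-trimethoxy-3-(methoxymethoxy)benzene F6. Sonogashira coupling of F6 with 6 (PdCl2(PPh3)2, CuI, Et3N, rt) gives 11.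

Step 8 (possible 5-exo closure to an aurone or acid-induced decomposition of the free ynone). The fallback sets out from 13, fixes the ring size before the phenols are unmasked, and comes back at 15. Diethylamine (EtOH, rt) adds to the ynone to give (E)-3-(diethylamino)-1-[4-methoxy-2,6-bis(methoxymethoxy)phenyl]-3-[2,4,5-trimethoxy-3-(methoxymethoxy)phenyl]prop-2-en-1-one F7; the alkene geometry is lost later and does not matter. Treatment of F7 with 3 M HCl in MeOH removes the MOM groups, and the freed phenol closes by addition–elimination at the amine-bearing carbon with loss of diethylamine, which can only give the six-membered pyranone 15.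

**Further compounds**
F1 | step 7 | 4-methoxy-2,6-bis(methoxymethoxy)benzaldehyde | COCOc1cc(OC)cc(OCOC)c1C=O
F2 | step 7 | rac-1-[4-methoxy-2,6-bis(methoxymethoxy)phenyl]-3-[2,4,5-trimethoxy-3-(methoxymethoxy)phenyl]prop-2-yn-1-ol | COCOc1cc(OC)cc(OCOC)c1C(O)C#Cc1cc(OC)c(OC)c(OCOC)c1OC
F3 | step 4 | trimethyl(2,4,5-trimethoxyphenyl)silane | COc1cc(OC)c([Si](C)(C)C)cc1OC
F4 | step 4 | 2,3,6-trimethoxy-5-(trimethylsilyl)phenol | COc1cc([Si](C)(C)C)c(OC)c(O)c1OC
F5 | step 4 | trimethyl[2,4,5-trimethoxy-3-(methoxymethoxy)phenyl]silane | COCOc1c(OC)c(OC)cc([Si](C)(C)C)c1OC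
F6 | step 4 | 1-iodo-2,4,5-trimethoxy-3-(methoxymethoxy)benzene | COCOc1c(OC)c(OC)cc(I)c1OC
F7 | step 8 | (E)-3-(diethylamino)-1-[4-methoxy-2,6-bis(methoxymethoxy)phenyl]-3-[2,4,5-trimethoxy-3-(methoxymethoxy)phenyl]prop-2-en-1-one | CCN(CC)/C(=C/C(=O)c1c(OCOC)cc(OC)cc1OCOC)c1cc(OC)c(OC)c(OCOC)c1OC
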